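**Plan**

- Ring numbering: C1 carries the isopropenyl group and the count runs so that the methyls sit on C4, C8 and C12, the acetates on C5 and C13 and the ketone on C10. The target is (1S,4R,5S,8S,12R,13R).
- Enabling feature: in the 14-membered ring the C10 carbonyl is γ to the C13 oxygen, so it can be carried as a C10≡C11 triple bond and unmasked by 5-endo-dig attack of the C13 hydroxyl on C10. The C1 isopropenyl alkene rules out an alkene-metathesis/hydrogenation alternative.
- Cuts, in retrosynthetic order: both acetates; C10=O back to C10≡C11; the ring at C10≡C11 (alkyne metathesis of a diyne); C12–C13 (aldol) with the C11 alkyne from the aldol carbonyl; C4–C5 and C3–C4 (two boronic ester homologations).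
- Forward: (R)-carvone gives the C13–C3 boronate; an ethyl carbenoid adds C4; a citronellal-derived C5–C10 carbenoid adds the eastern chain with its propynyl end; a propanoate aldol adds C11–C12; C11 becomes the second methyl-capped alkyne; metathesis closes the only ring; desilylation, hydration and acetylation finish.
- Stereochemistry: C1 from (R)-carvone, C8 from (S)-citronellal, C4 and C5 from (−)- and (+)-sparteine-controlled lithiation–borylation, C12 and C13 from an auxiliary-controlled syn aldol.

Key step: step 19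

Remark: the aldehyde carbon of the carvone degradation product is used as C13 and the carboxyl carbon as C3, which is why the (R)-enantiomer of carvone delivers (1S).
Remark: ethyl 2,4,6-triisopropylbenzoate and (S)-4-benzyl-3-propanoyl-1,3-thiazolidine-2-thione are taken as catalogue reagents; each is otherwise one acylation from the commercial acid or thione.
Remark: the γ-hydroxy ketone of step 21 is drawn open-chain; equilibration with its cyclic hemiketal is assumed not to hinder acetylation.

**Route**

Step 1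
Reactants: 1 (R)-(−)-carvone
Product: 2 (1R,4R,6R)-1-methyl-4-(prop-1-en-2-yl)-7-oxabicyclo[4.1.0]heptan-2-one
Conditions: 30% aq. H2O2, NaOH (cat.), MeOH, 0 °C
Reagents that add atoms: hydrogen peroxide, OO
Why: Weitz–Scheffer epoxidation, in which hydroperoxide adds only to the electron-poor enone double bond so that the isopropenyl group is untouched; the oxirane should form anti to the isopropenyl group, and both new stereocentres are destroyed in step 2.

Step 2
Reactants: 2 epoxy ketone
Product: 4 (R)-5-oxo-3-(prop-1-en-2-yl)pentanoic acid, via keto diol 3 (not isolated)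
Conditions: H5IO6 (2.5 equiv), THF/H2O (4:1), 0 °C → rt
Reagents that add atoms: water, O; orthoperiodic acid, OI(=O)(O)(O)(O)O
Why: Periodic acid opens the oxirane to keto diol 3 and then cleaves both the glycol bond and the α-hydroxy ketone bond (Malaprade-type cleavage), expelling the methyl-bearing carbon as acetic acid and leaving an aldehyde on one arm and a carboxyl on the other, so the two arms at the untouched isopropenyl-bearing stereocentre become chemically distinct.

Step 3
Reactants: 4 aldehyde acid
Product: 5 methyl (R)-5,5-dimethoxy-3-(prop-1-en-2-yl)pentanoate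
Conditions: HC(OMe)3, MeOH, TsOH·H2O (cat.), rt → 45 °C
Reagents that add atoms: methanol, CO; trimethyl orthoformate, COC(OC)OC
Why: Acid-catalysed acetalisation and Fischer esterification, driven by the orthoformate as water scavenger, mask the future C13 aldehyde as a base-stable dimethyl acetal and leave the C3 ester as the only reducible group; catalytic sulfonic acid in dry methanol should not add to the 1,1-disubstituted alkene.

Step 4
Reactants: 5 acetal ester
Product: 6 (S)-5,5-dimethoxy-3-(prop-1-en-2-yl)pentan-1-ol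
Conditions: LiAlH4, THF, 0 °C
Reagents that add atoms: none
Why: Hydride reduction of the ester to the primary C3 alcohol; acetal and alkene are inert to LiAlH4.

Step 5
Reactants: 6 alcohol
Product: 7 (R)-5-iodo-1,1-dimethoxy-3-(prop-1-en-2-yl)pentane
Conditions: I2, PPh3, imidazole, CH2Cl2, 0 °C → rt
Reagents that add atoms: iodine, II
Why: Appel-type iodination (oxyphosphonium activation, then SN2 by iodide) of an unhindered primary alcohol; imidazole buffers the medium so the acetal survives.

Step 6
Reactants: 7 iodide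
Product: 8 2-[(S)-5,5-dimethoxy-3-(prop-1-en-2-yl)pentyl]-4,4,5,5-tetramethyl-1,3,2-dioxaborolane
Conditions: B2pin2, CuI (10 mol%), PPh3 (13 mol%), LiOMe, DMF, rt
Reagents that add atoms: bis(pinacolato)diboron, CC1(C)OB(OC1(C)C)B1OC(C)(C)C(C)(C)O1
Why: Copper-catalysed borylation of a primary alkyl iodide with a boryl–copper species, a mild entry to the pinacol boronate that tolerates acetal and alkene.

Step 7
Reactants: 8 primary boronate; 9 ethyl 2,4,6-triisopropylbenzoate
Product: 12 2-[(2R,5S)-7,7-dimethoxy-5-(prop-1-en-2-yl)heptan-2-yl]-4,4,5,5-tetramethyl-1,3,2-dioxaborolane, via lithiated benzoate 10 (not isolated), via boronate complex 11 (not isolated)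
Conditions: 9, s-BuLi, (−)-sparteine, Et2O, −78 °C, 5 h; then 8, −78 °C, 1 h; then 35 °C, 12 h
Reagents that add atoms: none
Why: Lithiation–borylation (sparteine-mediated asymmetric deprotonation followed by 1,2-metallate rearrangement): s-BuLi/(−)-sparteine removes the pro-S α-proton of the ethyl ester to give the (S)-carbenoid 10, boron is attached with retention, and the C3 alkyl group then migrates antiperiplanar to the departing hindered benzoate with inversion, so C4 should arise with R configuration.

Step 8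
Reactants: 13 (S)-(−)-citronellal
Product: 14 (S)-1,1-dibromo-4,8-dimethylnona-1,7-diene
Conditions: CBr4, PPh3, Zn, CH2Cl2, rt; then 13, 0 °C → rt
Reagents that add atoms: carbon tetrabromide, BrC(Br)(Br)Br
Why: First stage of the Corey–Fuchs reaction, a Wittig-type olefination of the aldehyde with the dibromomethylidene ylide; the zinc protocol keeps the medium neutral and the trisubstituted alkene is unaffected.

Step 9
Reactants: 14 dibromodiene
Product: 16 (S)-2,6-dimethyldec-2-en-8-yne, via lithium acetylide 15 (not isolated)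
Conditions: n-BuLi (2.1 equiv), THF, −78 → 0 °C; then MeI, −78 °C → rt
Reagents that add atoms: iodomethane, CI
Why: Second stage of the Corey–Fuchs reaction: bromine–lithium exchange and Fritsch–Buttenberg–Wiechell rearrangement give the alkyne, the second equivalent of base gives acetylide 15, and methylation installs the cap that alkyne metathesis needs; the C8 stereocentre is remote from every reacting site.

Step 10
Reactants: 16 enyne
Product: 18 (S)-4-methyloct-6-yn-1-ol, via ynal 17 (not isolated)
Conditions: O3, CH2Cl2/MeOH, Sudan Red 7B, −78 °C; then NaBH4, −78 °C → rt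
Reagents that add atoms: ozone, [O-][O+]=O
Why: Chemoselective ozonolysis, since the electron-rich trisubstituted alkene reacts with ozone far faster than the internal alkyne and the dye marks the end point; borohydride then reduces the ozonolysis products directly to the C5 alcohol.

Step 11
Reactants: 18 alkynol
Product: 19 (S)-4-methyloct-6-yn-1-yl 2,4,6-triisopropylbenzoate
Conditions: 2,4,6-triisopropylbenzoic acid, PPh3, DIAD, THF, 0 °C → rt
Reagents that add atoms: 2,4,6-triisopropylbenzoic acid, CC(C)c1cc(C(C)C)c(C(=O)O)c(C(C)C)c1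
Why: Mitsunobu esterification of the primary alcohol gives the hindered benzoate whose carbonyl directs α-lithiation and whose carboxylate is the leaving group of the later rearrangement.

Step 12
Reactants: 12 secondary boronate; 19 benzoate
Product: 23 (3S,6R,7S,10S)-1,1-dimethoxy-6,10-dimethyl-3-(prop-1-en-2-yl)tetradec-12-yn-7-ol, via lithiated benzoate 20 (not isolated), via boronate complex 21 (not isolated), via boronic ester 22 (not isolated)
Conditions: 19, s-BuLi, (+)-sparteine, Et2O, −78 °C, 5 h; then 12, −78 °C, 2 h; then 35 °C, 16 h; then 2 M aq. NaOH, 30% H2O2, THF, 0 °C → rt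
Reagents that add atoms: hydrogen peroxide, OO
Why: Second lithiation–borylation, which unites the fragments: s-BuLi/(+)-sparteine removes the pro-R proton at C5 to give carbenoid 20, boronate 12 adds with retention, the C4 group migrates with retention at C4 and inversion at C5, and stereoretentive peroxide oxidation of the C5–B bond should give the anti (4R,5S) alcohol; carbonyl-directed α-lithiation is expected to outpace propargylic deprotonation at −78 °C.

Step 13
Reactants: 23 hydroxy acetal
Product: 25 (3S,6R,7S,10S)-6,10-dimethyl-3-(prop-1-en-2-yl)-7-[(triethylsilyl)oxy]tetradec-12-ynal, via pyridinium salt 24 (not isolated)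
Conditions: Et3SiOTf (3 equiv), 2,6-lutidine (4.5 equiv), CH2Cl2, 0 °C; then H2O, rt
Reagents that add atoms: triethylsilyl trifluoromethanesulfonate, CC[Si](CC)(CC)OS(=O)(=O)C(F)(F)F; water, O
Why: The silyl triflate/lutidine pair silylates the C5 hydroxyl and also converts the dimethyl acetal into pyridinium salt 24 by capture of the oxocarbenium ion (a known chemoselective acetal cleavage), and water then hydrolyses 24 to the aldehyde under non-acidic conditions that spare the silyl ether and the alkene.

Step 14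
Reactants: 25 aldehyde; 26 (S)-4-benzyl-3-propanoyl-1,3-thiazolidine-2-thione
Product: 28 (S)-4-benzyl-3-[(2S,3R,5S,8R,9S,12S)-3-hydroxy-2,8,12-trimethyl-5-(prop-1-en-2-yl)-9-(triethylsilyloxy)hexadec-14-ynoyl]-1,3-thiazolidine-2-thione, via titanium enolate 27 (not isolated)
Conditions: 26, TiCl4 (1.05 equiv), i-Pr2NEt (1.1 equiv), N-methyl-2-pyrrolidinone (1.1 equiv), CH2Cl2, 0 °C; then 25, −78 → 0 °C
Reagents that add atoms: none
Why: Evans-type syn aldol of the chlorotitanium Z-enolate of an N-acyl thiazolidinethione through the non-chelated Zimmerman–Traxler chair, in which the (S)-benzyl group screens one enolate face, so the unbranched aldehyde should give the syn (12S,13R) adduct.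

Step 15
Reactants: 28 aldol adduct
Product: 29 (S)-4-benzyl-3-[(2S,3R,5S,8R,9S,12S)-2,8,12-trimethyl-5-(prop-1-en-2-yl)-3,9-bis(triethylsilyloxy)hexadec-14-ynoyl]-1,3-thiazolidine-2-thione
Conditions: Et3SiOTf, 2,6-lutidine, CH2Cl2, −78 → 0 °C
Reagents that add atoms: triethylsilyl trifluoromethanesulfonate, CC[Si](CC)(CC)OS(=O)(=O)C(F)(F)F
Why: Silylation of the C13 hydroxyl blocks retro-aldol cleavage and matches the C5 protecting group for joint removal later.

Step 16
Reactants: 29 silylated thioimide
Product: 30 (2S,3R,5S,8R,9S,12S)-2,8,12-trimethyl-5-(prop-1-en-2-yl)-3,9-bis[(triethylsilyl)oxy]hexadec-14-ynal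
Conditions: i-Bu2AlH, CH2Cl2, −78 °C
Reagents that add atoms: none
Why: The activated thioimide is reduced at −78 °C to a tetrahedral aluminate that collapses to the aldehyde only on work-up and releases the auxiliary; these non-basic conditions should not epimerise C12.

Step 17
Reactants: 30 aldehyde
Product: 31 (3R,4R,6S,9R,10S,13S)-1,1-dibromo-3,9,13-trimethyl-6-(prop-1-en-2-yl)-4,10-bis[(triethylsilyl)oxy]heptadec-1-en-15-yne
Conditions: CBr4, PPh3, Zn, CH2Cl2, rt; then 30, 0 °C
Reagents that add atoms: carbon tetrabromide, BrC(Br)(Br)Br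
Why: Corey–Fuchs dibromo-olefination (Wittig type) converts the C11 aldehyde into the 1,1-dibromoalkene; the neutral zinc/phosphine protocol should leave C12 and the silyl ethers intact.

Step 18
Reactants: 31 dibromoalkene
Product: 33 (4R,5R,7S,10R,11S,14S)-4,10,14-trimethyl-7-(prop-1-en-2-yl)-5,11-bis[(triethylsilyl)oxy]octadeca-2,16-diyne, via lithium acetylide 32 (not isolated)
Conditions: n-BuLi (2.2 equiv), THF, −78 °C; then MeI, −78 °C → rt
Reagents that add atoms: iodomethane, CI
Why: Bromine–lithium exchange, Fritsch–Buttenberg–Wiechell rearrangement and methylation of acetylide 32 complete the second methyl-capped alkyne; the C12 methine is not acidic enough to be touched at −78 °C.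

Step 19
Reactants: 33 diyne
Product: 34 (1S,4R,5S,8S,12R,13R)-4,8,12-trimethyl-1-(prop-1-en-2-yl)-5,13-bis[(triethylsilyl)oxy]cyclotetradec-10-yne
Conditions: Mo(≡CC6H4OMe-4)(OSiPh3)3 (10 mol%), 5 Å molecular sieves, toluene (0.002 M), 25 → 60 °C
Reagents that add atoms: none
Why: The molybdenum alkylidyne adds to one propynyl terminus by [2+2] cycloaddition to a metallacyclobutadiene, cycloreversion leaves the substrate on the metal as a new alkylidyne at C10 or C11, and a second cycloaddition/cycloreversion with the other terminus forms the C10≡C11 bond while the two methyl caps leave together as but-2-yne. The closest known reaction type is ring-closing alkyne metathesis of α,ω-bis(propynyl) chains to 12- to 20-membered cycloalkynes with silanolate-supported molybdenum alkylidynes. The single ring, the 14-membered carbocycle, closes head-to-tail at C10≡C11 and is unstrained because the near-linear C9–C12 unit is easily spanned by ten further ring atoms. No stereocentre is formed, and the existing ones, including the propargylic C12, are safe because the process is neutral and non-basic. The step needs alkyne-over-alkene chemoselectivity, which is intrinsic since alkylidynes do not engage the isopropenyl group, and cyclisation over oligomerisation, which is secured by 2 mM dilution, by the reversibility that feeds acyclic oligomers back to the monomeric ring and by trapping but-2-yne in the sieves. In the substrate, both oxygens are silyl-capped so no protic group degrades the catalyst, and the methyl caps prevent the polymerisation typical of terminal alkynes.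

Step 20
Reactants: 34 cycloalkyne
Product: 35 (1S,4R,5S,8S,12R,13R)-4,8,12-trimethyl-1-(prop-1-en-2-yl)cyclotetradec-10-yne-5,13-diol
Conditions: HF·pyridine, pyridine, THF, 0 °C → rt
Reagents that add atoms: none
Why: Fluoride-mediated cleavage of both triethylsilyl ethers frees the C13 hydroxyl needed as internal nucleophile and the C5 hydroxyl for the final acylation; buffered HF·pyridine does not affect alkyne or alkene.

Step 21
Reactants: 35 cycloalkyne diol
Product: 37 (1S,4R,5S,8S,12R,13R)-5,13-dihydroxy-4,8,12-trimethyl-1-(prop-1-en-2-yl)cyclotetradecan-10-one, via dihydrofuran 36 (not isolated)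
Conditions: Ph3PAuNTf2 (5 mol%), THF/H2O (10:1), 25 °C; then TsOH·H2O (10 mol%), 25 °C
Reagents that add atoms: water, O
Why: Gold-catalysed hydroalkoxylation followed by enol ether hydrolysis: π-activation of the alkyne by the cationic monovalent gold complex lets the C13 hydroxyl attack C10 in the only feasible 5-endo-dig mode (attack at C11 would need a four-membered ring and the C5 hydroxyl is seven atoms away), protodeauration gives enol ether 36, and acid hydrolysis places the carbonyl at C10 only; the isolated alkene is not activated.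

Step 22
Reactants: 37 dihydroxy ketone
Product: 38 (1S,4R,5S,8S,12R,13R)-4,8,12-trimethyl-10-oxo-1-(prop-1-en-2-yl)cyclotetradecane-5,13-diyl diacetate (CNP0328624.1)
Conditions: Ac2O, pyridine, DMAP (cat.), CH2Cl2, rt
Reagents that add atoms: acetic anhydride, CC(=O)OC(C)=O
Why: DMAP-catalysed acylation of both secondary hydroxyls; acetylation of the open γ-hydroxy ketone form drains any cyclic hemiketal and should give the target.

**Compound list**

1 | (R)-(−)-carvone | C=C(C)[C@@H]1CC=C(C)C(=O)C1 | starting material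
2 | (1R,4R,6R)-1-methyl-4-(prop-1-en-2-yl)-7-oxabicyclo[4.1.0]heptan-2-one | C=C(C)[C@@H]1C[C@H]2O[C@@]2(C)C(=O)C1 | intermediate
3 | (2R,3S,5R)-2,3-dihydroxy-2-methyl-5-(prop-1-en-2-yl)cyclohexan-1-one (keto diol; not isolated) | C=C(C)[C@@H]1C[C@H](O)[C@@](C)(O)C(=O)C1 | intermediate
4 | (R)-5-oxo-3-(prop-1-en-2-yl)pentanoic acid | O=CC[C@@H](C(C)=C)CC(=O)O | intermediate
5 | methyl (R)-5,5-dimethoxy-3-(prop-1-en-2-yl)pentanoate | COC(OC)C[C@@H](C(C)=C)CC(=O)OC | intermediate
6 | (S)-5,5-dimethoxy-3-(prop-1-en-2-yl)pentan-1-ol | COC(OC)C[C@@H](C(C)=C)CCO | intermediate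
7 | (R)-5-iodo-1,1-dimethoxy-3-(prop-1-en-2-yl)pentane | COC(OC)C[C@@H](C(C)=C)CCI | intermediate
8 | 2-[(S)-5,5-dimethoxy-3-(prop-1-en-2-yl)pentyl]-4,4,5,5-tetramethyl-1,3,2-dioxaborolane | COC(OC)C[C@@H](C(C)=C)CCB1OC(C)(C)C(C)(C)O1 | intermediate
9 | ethyl 2,4,6-triisopropylbenzoate | CCOC(=O)c1c(C(C)C)cc(C(C)C)cc1C(C)C | starting material
10 | (S)-1-lithioethyl 2,4,6-triisopropylbenzoate, sparteine-bound (lithiated benzoate; not isolated) | C[C@H]([Li])OC(=O)c1c(C(C)C)cc(C(C)C)cc1C(C)C | intermediate
11 | lithium boronate complex of 8 and 10 (not isolated) | [Li+].C[C@@H](OC(=O)c1c(C(C)C)cc(C(C)C)cc1C(C)C)[B-]1(CC[C@H](C(C)=C)CC(OC)OC)OC(C)(C)C(C)(C)O1 | intermediate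
12 | 2-[(2R,5S)-7,7-dimethoxy-5-(prop-1-en-2-yl)heptan-2-yl]-4,4,5,5-tetramethyl-1,3,2-dioxaborolane | COC(OC)C[C@@H](C(C)=C)CC[C@@H](C)B1OC(C)(C)C(C)(C)O1 | intermediate
13 | (S)-(−)-citronellal | CC(C)=CCC[C@H](C)CC=O | starting material
14 | (S)-1,1-dibromo-4,8-dimethylnona-1,7-diene | CC(C)=CCC[C@H](C)CC=C(Br)Br | intermediate
15 | [(S)-4,8-dimethylnon-7-en-1-yn-1-yl]lithium (not isolated) | CC(C)=CCC[C@H](C)CC#C[Li] | intermediate
16 | (S)-2,6-dimethyldec-2-en-8-yne | CC(C)=CCC[C@H](C)CC#CC | intermediate
17 | (S)-4-methyloct-6-ynal (not isolated) | O=CCC[C@H](C)CC#CC | intermediate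
18 | (S)-4-methyloct-6-yn-1-ol | OCCC[C@H](C)CC#CC | intermediate
19 | (S)-4-methyloct-6-yn-1-yl 2,4,6-triisopropylbenzoate | CC#CC[C@@H](C)CCCOC(=O)c1c(C(C)C)cc(C(C)C)cc1C(C)C | intermediate
20 | (1R,4S)-1-lithio-4-methyloct-6-yn-1-yl 2,4,6-triisopropylbenzoate, sparteine-bound (not isolated) | CC#CC[C@@H](C)CC[C@@H]([Li])OC(=O)c1c(C(C)C)cc(C(C)C)cc1C(C)C | intermediate
21 | lithium boronate complex of 12 and 20 (not isolated) | [Li+].CC#CC[C@@H](C)CC[C@H](OC(=O)c1c(C(C)C)cc(C(C)C)cc1C(C)C)[B-]1([C@H](C)CC[C@H](C(C)=C)CC(OC)OC)OC(C)(C)C(C)(C)O1 | intermediate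
22 | 2-[(3S,6R,7S,10S)-1,1-dimethoxy-6,10-dimethyl-3-(prop-1-en-2-yl)tetradec-12-yn-7-yl]-4,4,5,5-tetramethyl-1,3,2-dioxaborolane (not isolated) | COC(OC)C[C@@H](C(C)=C)CC[C@@H](C)[C@@H](B1OC(C)(C)C(C)(C)O1)CC[C@H](C)CC#CC | intermediate
23 | (3S,6R,7S,10S)-1,1-dimethoxy-6,10-dimethyl-3-(prop-1-en-2-yl)tetradec-12-yn-7-ol | COC(OC)C[C@@H](C(C)=C)CC[C@@H](C)[C@@H](O)CC[C@H](C)CC#CC | intermediate
24 | 1-[(3S,6R,7S,10S)-1-methoxy-6,10-dimethyl-3-(prop-1-en-2-yl)-7-(triethylsilyloxy)tetradec-12-yn-1-yl]-2,6-dimethylpyridinium triflate, epimers at the N,O-acetal carbon (not isolated) | COC(C[C@@H](C(C)=C)CC[C@@H](C)[C@@H](O[Si](CC)(CC)CC)CC[C@H](C)CC#CC)[n+]1c(C)cccc1C.[O-]S(=O)(=O)C(F)(F)F | intermediate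
25 | (3S,6R,7S,10S)-6,10-dimethyl-3-(prop-1-en-2-yl)-7-[(triethylsilyl)oxy]tetradec-12-ynal | O=CC[C@@H](C(C)=C)CC[C@@H](C)[C@@H](O[Si](CC)(CC)CC)CC[C@H](C)CC#CC | intermediate
26 | (S)-4-benzyl-3-propanoyl-1,3-thiazolidine-2-thione | CCC(=O)N1[C@@H](Cc2ccccc2)CSC1=S | starting material
27 | trichlorotitanium Z-enolate of 26 (not isolated) | C/C=C(\O[Ti](Cl)(Cl)Cl)N1[C@@H](Cc2ccccc2)CSC1=S | intermediate
28 | (S)-4-benzyl-3-[(2S,3R,5S,8R,9S,12S)-3-hydroxy-2,8,12-trimethyl-5-(prop-1-en-2-yl)-9-(triethylsilyloxy)hexadec-14-ynoyl]-1,3-thiazolidine-2-thione | CC#CC[C@@H](C)CC[C@H](O[Si](CC)(CC)CC)[C@H](C)CC[C@H](C(C)=C)C[C@@H](O)[C@H](C)C(=O)N1[C@@H](Cc2ccccc2)CSC1=S | intermediate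
29 | (S)-4-benzyl-3-[(2S,3R,5S,8R,9S,12S)-2,8,12-trimethyl-5-(prop-1-en-2-yl)-3,9-bis(triethylsilyloxy)hexadec-14-ynoyl]-1,3-thiazolidine-2-thione | CC#CC[C@@H](C)CC[C@H](O[Si](CC)(CC)CC)[C@H](C)CC[C@H](C(C)=C)C[C@@H](O[Si](CC)(CC)CC)[C@H](C)C(=O)N1[C@@H](Cc2ccccc2)CSC1=S | intermediate
30 | (2S,3R,5S,8R,9S,12S)-2,8,12-trimethyl-5-(prop-1-en-2-yl)-3,9-bis[(triethylsilyl)oxy]hexadec-14-ynal | CC#CC[C@@H](C)CC[C@H](O[Si](CC)(CC)CC)[C@H](C)CC[C@H](C(C)=C)C[C@@H](O[Si](CC)(CC)CC)[C@H](C)C=O | intermediate
31 | (3R,4R,6S,9R,10S,13S)-1,1-dibromo-3,9,13-trimethyl-6-(prop-1-en-2-yl)-4,10-bis[(triethylsilyl)oxy]heptadec-1-en-15-yne | CC#CC[C@@H](C)CC[C@H](O[Si](CC)(CC)CC)[C@H](C)CC[C@H](C(C)=C)C[C@@H](O[Si](CC)(CC)CC)[C@H](C)C=C(Br)Br | intermediate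
32 | lithium acetylide from 31 at C11 (not isolated) | CC#CC[C@@H](C)CC[C@H](O[Si](CC)(CC)CC)[C@H](C)CC[C@H](C(C)=C)C[C@@H](O[Si](CC)(CC)CC)[C@H](C)C#C[Li] | intermediate
33 | (4R,5R,7S,10R,11S,14S)-4,10,14-trimethyl-7-(prop-1-en-2-yl)-5,11-bis[(triethylsilyl)oxy]octadeca-2,16-diyne | CC#CC[C@@H](C)CC[C@H](O[Si](CC)(CC)CC)[C@H](C)CC[C@H](C(C)=C)C[C@@H](O[Si](CC)(CC)CC)[C@H](C)C#CC | intermediate
34 | (1S,4R,5S,8S,12R,13R)-4,8,12-trimethyl-1-(prop-1-en-2-yl)-5,13-bis[(triethylsilyl)oxy]cyclotetradec-10-yne (plan numbering) | C=C(C)[C@H]1CC[C@@H](C)[C@@H](O[Si](CC)(CC)CC)CC[C@H](C)CC#C[C@@H](C)[C@H](O[Si](CC)(CC)CC)C1 | intermediate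
35 | (1S,4R,5S,8S,12R,13R)-4,8,12-trimethyl-1-(prop-1-en-2-yl)cyclotetradec-10-yne-5,13-diol (plan numbering) | C=C(C)[C@H]1CC[C@@H](C)[C@@H](O)CC[C@H](C)CC#C[C@@H](C)[C@H](O)C1 | intermediate
36 | bicyclic 2,3-dihydrofuran with an O13–C10 bond and a C10=C11 double bond, C5 hydroxyl free (not isolated) | C=C(C)[C@H]1CC[C@@H](C)[C@@H](O)CC[C@H](C)CC2=C[C@@H](C)[C@H](O2)C1 | intermediate
37 | (1S,4R,5S,8S,12R,13R)-5,13-dihydroxy-4,8,12-trimethyl-1-(prop-1-en-2-yl)cyclotetradecan-10-one (plan numbering) | C=C(C)[C@H]1CC[C@@H](C)[C@@H](O)CC[C@H](C)CC(=O)C[C@@H](C)[C@H](O)C1 | intermediate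
38 | (1S,4R,5S,8S,12R,13R)-4,8,12-trimethyl-10-oxo-1-(prop-1-en-2-yl)cyclotetradecane-5,13-diyl diacetate (CNP0328624.1) | C=C(C)[C@H]1CC[C@@H](C)[C@@H](OC(C)=O)CC[C@H](C)CC(=O)C[C@@H](C)[C@H](OC(C)=O)C1 | target

**Count and risks**

Total step count: 22. Longest linear sequence: 18 steps (steps 1–7 and 12–22, from (R)-carvone); the citronellal branch (steps 8–11) joins at step 12.

Steps most likely to fail:

1. Step 12. During the long low-temperature metalation the base may also deprotonate the propargylic methyl of the alkyne in 19, which would erode the carbenoid and leave boronate 12 unconsumed. The fallback postpones the methyl cap and sets out from 14 and 12. Treatment of 14 with n-BuLi and trapping with Me3SiCl would give [(S)-4,8-dimethylnon-7-en-1-yn-1-yl]trimethylsilane F1. Ozonolysis with NaBH4 work-up would give (S)-4-methyl-7-(trimethylsilyl)hept-6-yn-1-ol F2, and Mitsunobu esterification its 2,4,6-triisopropylbenzoate F3, which has no propargylic methyl. Lithiation of F3 with s-BuLi/(+)-sparteine, addition of 12, rearrangement, peroxide oxidation and K2CO3/MeOH would give the terminal alkyne (3S,6R,7S,10S)-1,1-dimethoxy-6,10-dimethyl-3-(prop-1-en-2-yl)tridec-12-yn-7-ol F4. Silylation with Et3SiCl/imidazole would give the triethylsilyl ether F5, n-BuLi then MeI the methyl-capped silyl ether acetal F6, and acetal cleavage with Et3SiOTf/2,6-lutidine then water rejoins the route at 25.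

2. Step 13. The tandem silylation and acetal cleavage may stall at the pyridinium stage or shed the new silyl ether on hydrolysis, and the nascent aldehyde could cyclise onto the isopropenyl group if silyl triflate survives the quench. The fallback separates the two events and sets out from 23. Transacetalisation with pyridinium p-toluenesulfonate in wet acetone would give (3S,6R,7S,10S)-7-hydroxy-6,10-dimethyl-3-(prop-1-en-2-yl)tetradec-12-ynal F7, and silylation with Et3SiCl/imidazole in DMF returns to 25.

3. Step 21. After oxyauration the C5 hydroxyl may capture the oxocarbenium ion across the ring, or hydrolysis may stop at cyclic hemiketal and ketal mixtures, so that the ketone is not released cleanly. The fallback isolates a defined ketal first and sets out from 35. Ph3PAuNTf2 in dry methanol would give the bicyclic mixed methyl ketal F8 (5-endo-dig oxyauration, then addition of solvent methanol to the enol ether). After purification, hydrolysis with aqueous acetic acid in THF returns to 37.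

Further compounds
F1 | step 12 | [(S)-4,8-dimethylnon-7-en-1-yn-1-yl]trimethylsilane | CC(C)=CCC[C@H](C)CC#C[Si](C)(C)C
F2 | step 12 | (S)-4-methyl-7-(trimethylsilyl)hept-6-yn-1-ol | OCCC[C@H](C)CC#C[Si](C)(C)C
F3 | step 12 | (S)-4-methyl-7-(trimethylsilyl)hept-6-yn-1-yl 2,4,6-triisopropylbenzoate | C[Si](C)(C)C#CC[C@@H](C)CCCOC(=O)c1c(C(C)C)cc(C(C)C)cc1C(C)C
F4 | step 12 | (3S,6R,7S,10S)-1,1-dimethoxy-6,10-dimethyl-3-(prop-1-en-2-yl)tridec-12-yn-7-ol | COC(OC)C[C@@H](C(C)=C)CC[C@@H](C)[C@@H](O)CC[C@H](C)CC#C
F5 | step 12 | triethylsilyl ether of F4 | COC(OC)C[C@@H](C(C)=C)CC[C@@H](C)[C@@H](O[Si](CC)(CC)CC)CC[C@H](C)CC#C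
F6 | step 12 | triethyl{[(3S,6R,7S,10S)-1,1-dimethoxy-6,10-dimethyl-3-(prop-1-en-2-yl)tetradec-12-yn-7-yl]oxy}silane | COC(OC)C[C@@H](C(C)=C)CC[C@@H](C)[C@@H](O[Si](CC)(CC)CC)CC[C@H](C)CC#CC
F7 | step 13 | (3S,6R,7S,10S)-7-hydroxy-6,10-dimethyl-3-(prop-1-en-2-yl)tetradec-12-ynal | O=CC[C@@H](C(C)=C)CC[C@@H](C)[C@@H](O)CC[C@H](C)CC#CC
F8 | step 21 | bicyclic C10 methyl ketal with an O13–C10 bond, C5 hydroxyl free, both C10 epimers | C=C(C)[C@H]1CC[C@@H](C)[C@@H](O)CC[C@H](C)CC2(OC)C[C@@H](C)[C@H](O2)C1
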